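Abietane numbering (C1–C20) is used throughout.

**Plan**
- Retrosynthesis, late cuts: the C12 acetate and the C11/C14 quinone go back to an 11,12,14-trimethoxyarene. The C6=C7 alkene goes back to a 7-acetoxy-6-sulfone (Julia–Lythgoe).
- Retrosynthesis, core cuts: C3–C4 and C5–C6 are cut together, which unfolds rings A and B to a monocyclic unsaturated δ-lactone. C6–C7 is cut to an aryl aldehyde and methyl phenyl sulfone, and C4=C5 to an aldehyde and a phosphonopropionate. C9–C10 and C1–C10 are cut to an aryl bromide, dimethyl malonate and 1-chloro-3-iodopropane.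
- Enabling feature: C10 is the pivot of the lactone ring O–C20–C10–C5=C4–C19. It holds ring C (with a C7–C6 arm on C8) on one face and the chain C1–C2–C3 on the other. C5 is the β-carbon and C4 the α-carbon of C19=O, so a C6 carbanion adding to C5 leaves a C4 enolate 1,3-diaxial to C3–I.
- Forward order: ring C is bought, the lactone ring is made next, rings B and A close in one operation, and ring C is oxidised last.
- Stereochemistry: C10 comes from a catalytic enantioselective desymmetrisation of a prochiral 1,3-diol. C5 and C4 are relayed from C10 by the two tethers in the key step. C6 and C7 are transient.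

Key step: step 14

Assumption: 2,4,5-trimethoxytoluene and ethyl 2-[bis(2,2,2-trifluoroethoxy)phosphoryl]propanoate are taken as catalogue compounds.

Step 1
Reactants: 1 2,4,5-trimethoxytoluene; 2 acetone
Product: 4 2-(2,3,6-trimethoxy-5-methylphenyl)propan-2-ol, via aryllithium 3 (not isolated)
Conditions: n-BuLi, THF, 0 °C to rt; then 2, −78 °C to rt; H2O
Reagents that add atoms: none
Why: Directed ortho-metalation followed by 1,2-addition: the ring C–H between the two methoxy groups (future C13) is the most acidic site of 1, so n-BuLi lithiates there and the aryllithium adds to acetone.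

Step 2
Reactants: 4 2-(2,3,6-trimethoxy-5-methylphenyl)propan-2-ol
Product: 5 3-isopropyl-2,4,5-trimethoxytoluene
Conditions: Et3SiH, CF3CO2H, CH2Cl2, 0 °C to rt
Reagents that add atoms: none
Why: Ionic hydrogenation: the acid ionises the tertiary benzylic alcohol to a cation stabilised by two ortho methoxy groups and Et3SiH transfers hydride to it, which leaves the isopropyl group.

Step 3
Reactants: 5 3-isopropyl-2,4,5-trimethoxytoluene
Product: 6 2-bromo-5-isopropyl-3,4,6-trimethoxytoluene
Conditions: NBS, MeCN, 0 °C, dark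
Reagents that add atoms: N-bromosuccinimide, BrN1C(=O)CCC1=O
Why: Electrophilic aromatic bromination: 5 has a single ring C–H (future C9), activated by its ortho methoxy group and by the ortho and para alkyl groups, so no regiochemical choice arises.

Step 4
Reactants: 6 2-bromo-5-isopropyl-3,4,6-trimethoxytoluene; 7 dimethyl malonate
Product: 8 dimethyl 2-(4-isopropyl-2,3,5-trimethoxy-6-methylphenyl)malonate
Conditions: Pd(OAc)2 (2 mol %), P(t-Bu)3·HBF4 (4 mol %), K3PO4, toluene, 100 °C
Reagents that add atoms: none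
Why: Palladium-catalysed α-arylation of a malonate: the bulky electron-rich phosphine gives a monoligated zerovalent palladium species that inserts into hindered electron-rich aryl bromides, a coupling that is known for 2,6-dialkylaryl bromides.

Step 5
Reactants: 8 dimethyl 2-(4-isopropyl-2,3,5-trimethoxy-6-methylphenyl)malonate; 9 1-chloro-3-iodopropane
Product: 11 dimethyl 2-(3-chloropropyl)-2-(4-isopropyl-2,3,5-trimethoxy-6-methylphenyl)malonate, via sodium enolate 10 (not isolated)
Conditions: NaH, DMF, 0 °C; then 9, 50 °C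
Reagents that add atoms: none
Why: SN2 alkylation of a malonate enolate: the soft enolate displaces iodide far faster than chloride, which builds the still prochiral quaternary carbon C10 and keeps a latent leaving group on C3.

Step 6
Reactants: 11 dimethyl 2-(3-chloropropyl)-2-(4-isopropyl-2,3,5-trimethoxy-6-methylphenyl)malonate
Product: 12 2-(3-chloropropyl)-2-(4-isopropyl-2,3,5-trimethoxy-6-methylphenyl)propane-1,3-diol
Conditions: LiAlH4, THF, 0 °C to rt
Reagents that add atoms: none
Why: Ester reduction by LiAlH4: both ester groups are reduced to the two enantiotopic hydroxymethyl groups, whereas a primary alkyl chloride reacts much more slowly with hydride at this temperature.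

Step 7
Reactants: 12 2-(3-chloropropyl)-2-(4-isopropyl-2,3,5-trimethoxy-6-methylphenyl)propane-1,3-diol
Product: 13 (S)-5-chloro-2-(hydroxymethyl)-2-(4-isopropyl-2,3,5-trimethoxy-6-methylphenyl)pentyl benzoate
Conditions: BzCl, CuCl2 (10 mol %), chiral Ph-PyBOX ligand (11 mol %, the antipode that acylates the pro-S arm), Et3N, THF, −20 °C
Reagents that add atoms: benzoyl chloride, O=C(Cl)c1ccccc1
Why: Catalytic enantioselective desymmetrisation of a 2,2-disubstituted propane-1,3-diol by monobenzoylation: the chiral copper complex chelates the diol and activates one enantiotopic hydroxyl group, and benzoylation of the pro-S arm (future C20) fixes C10 in the configuration of the target.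

Step 8
Reactants: 13 (S)-5-chloro-2-(hydroxymethyl)-2-(4-isopropyl-2,3,5-trimethoxy-6-methylphenyl)pentyl benzoate
Product: 14 (R)-5-chloro-2-formyl-2-(4-isopropyl-2,3,5-trimethoxy-6-methylphenyl)pentyl benzoate
Conditions: Dess–Martin periodinane, CH2Cl2, rt
Reagents that add atoms: none
Why: Dess–Martin oxidation: the free neopentyl alcohol (future C5) is oxidised under neutral conditions that avoid 1,3-benzoyl migration, and the aldehyde has no α-hydrogen, so C10 is safe.

Step 9
Reactants: 14 (R)-5-chloro-2-formyl-2-(4-isopropyl-2,3,5-trimethoxy-6-methylphenyl)pentyl benzoate; 15 ethyl 2-[bis(2,2,2-trifluoroethoxy)phosphoryl]propanoate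
Product: 17 ethyl (R,Z)-4-[(benzoyloxy)methyl]-7-chloro-4-(4-isopropyl-2,3,5-trimethoxy-6-methylphenyl)-2-methylhept-2-enoate, via potassium phosphonate anion 16 (not isolated)
Conditions: 15, KHMDS, 18-crown-6, THF, −78 °C; then 14, −78 to −20 °C
Reagents that add atoms: none
Why: Still–Gennari variant of the Horner–Wadsworth–Emmons olefination: the trifluoroethyl phosphonate and the crown-ether-separated potassium ion make elimination faster than equilibration, which should give the (Z)-trisubstituted enoate in which C19 is cis to C10.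

Step 10
Reactants: 17 ethyl (R,Z)-4-[(benzoyloxy)methyl]-7-chloro-4-(4-isopropyl-2,3,5-trimethoxy-6-methylphenyl)-2-methylhept-2-enoate
Product: 19 (R)-5-(3-chloropropyl)-5-(4-isopropyl-2,3,5-trimethoxy-6-methylphenyl)-3-methyl-5,6-dihydro-2H-pyran-2-one, via hydroxy enoate 18 (not isolated)
Conditions: K2CO3 (cat.), MeOH, rt
Reagents that add atoms: none
Why: Transesterification and lactonisation: methoxide removes the benzoate and the freed C20 hydroxyl group, held cis to the ester by the (Z)-alkene, closes the six-membered unsaturated lactone.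

Step 11
Reactants: 19 (R)-5-(3-chloropropyl)-5-(4-isopropyl-2,3,5-trimethoxy-6-methylphenyl)-3-methyl-5,6-dihydro-2H-pyran-2-one
Product: 21 2-[(R)-3-(3-chloropropyl)-5-methyl-6-oxo-3,6-dihydro-2H-pyran-3-yl]-5-isopropyl-3,4,6-trimethoxybenzaldehyde, via benzylic alcohol 20 (not isolated)
Conditions: DDQ (2.5 equiv), 1,4-dioxane–H2O, rt to 50 °C
Reagents that add atoms: water, O
Why: Benzylic oxidation by hydride abstraction with DDQ in an aqueous medium: the methyl group (C7) is para to the C11 and ortho to the C14 methoxy group, water traps its cation and the alcohol is oxidised on to the aldehyde, whereas the isopropyl C–H lies in the ring plane between two methoxy groups and overlaps poorly with the ring.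

Step 12
Reactants: 21 2-[(R)-3-(3-chloropropyl)-5-methyl-6-oxo-3,6-dihydro-2H-pyran-3-yl]-5-isopropyl-3,4,6-trimethoxybenzaldehyde; 22 methyl phenyl sulfone
Product: 24 (R)-5-(3-chloropropyl)-5-{2-[1-hydroxy-2-(phenylsulfonyl)ethyl]-4-isopropyl-3,5,6-trimethoxyphenyl}-3-methyl-5,6-dihydro-2H-pyran-2-one (both C7 epimers), via lithiated sulfone 23 (not isolated)
Conditions: 22, n-BuLi, THF, −78 °C; then 21, −78 °C; AcOH quench at −78 °C
Reagents that add atoms: none
Why: First half of a Julia–Lythgoe olefination: the lithiated sulfone adds to the aldehyde at −78 °C much faster than it attacks the hindered unsaturated lactone or the alkyl chloride, which brings in C6, and the C7 epimers are both used because C7 becomes planar in step 15.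

Step 13
Reactants: 24 (R)-5-(3-chloropropyl)-5-{2-[1-hydroxy-2-(phenylsulfonyl)ethyl]-4-isopropyl-3,5,6-trimethoxyphenyl}-3-methyl-5,6-dihydro-2H-pyran-2-one
Product: 25 (R)-5-{2-[1-hydroxy-2-(phenylsulfonyl)ethyl]-4-isopropyl-3,5,6-trimethoxyphenyl}-5-(3-iodopropyl)-3-methyl-5,6-dihydro-2H-pyran-2-one (both C7 epimers)
Conditions: NaI, acetone, reflux
Reagents that add atoms: sodium iodide, [Na+].[I-]
Why: Finkelstein reaction: precipitation of NaCl from acetone drives the exchange of the primary chloride on C3 for the better leaving group iodide under neutral conditions.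

Step 14
Reactants: 25 (R)-5-{2-[1-hydroxy-2-(phenylsulfonyl)ethyl]-4-isopropyl-3,5,6-trimethoxyphenyl}-5-(3-iodopropyl)-3-methyl-5,6-dihydro-2H-pyran-2-one
Product: 29 (4S,5R,10R)-7-acetoxy-11,12,14-trimethoxy-6-(phenylsulfonyl)abieta-8,11,13-trien-19,20-olide (C6/C7 epimers), via dilithio dianion 26 (not isolated), via tricyclic lactone enolate 27 (not isolated), via tetracyclic alkoxide 28 (not isolated)
Conditions: LDA (2.3 equiv), THF–DMPU, −78 to 0 °C; then Ac2O, 0 °C to rt
Reagents that add atoms: acetic anhydride, CC(=O)OC(C)=O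
Why: LDA removes the O–H and one C6–H of 25; the α-sulfonyl carbanion of 26 adds to C5, the β-carbon of the unsaturated lactone, which closes ring B (6-exo-trig) and makes C4 the lithium enolate 27, and this enolate displaces iodide from C3 (6-exo-tet), which forms C3–C4, closes ring A and completes the 3-oxabicyclo[3.3.1]nonan-2-one core. The closest known reaction type is the Michael-initiated ring closure, in which a sulfonyl carbanion adds to an ω-halo-α,β-unsaturated ester and the enolate is alkylated intramolecularly. C5 is set by the first tether: C6 hangs from C8 of the aryl group on C10 and can reach only the lactone face syn to that aryl group and anti to the pseudoaxial C1–C3 chain, so H-5 ends anti to C20 (trans A/B fusion). C4 is set by the second tether: the chain lies on the opposite face, 1,3-diaxial to the enolate carbon, only that face can be alkylated, and so C19 and C20 stay cis in the bridging lactone while the methyl group points outward. The step needs bond formation at C5 before any reaction at C3 and an enolate that survives until it reaches C3; direct attack of C6 on C3 would need an eight-membered transition state, and the only acidic C–H left after the Michael step is C6–H, whose removal is disfavoured next to the C7 alkoxide. The C6 and C7 centres form as mixtures that step 15 erases, and acetic anhydride traps alkoxide 28 as 29.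

Step 15
Reactants: 29 (4S,5R,10R)-7-acetoxy-11,12,14-trimethoxy-6-(phenylsulfonyl)abieta-8,11,13-trien-19,20-olide
Product: 30 (4S,5R,10R)-11,12,14-trimethoxyabieta-6,8,11,13-tetraen-19,20-olide
Conditions: SmI2 (excess), THF–DMPU, rt
Reagents that add atoms: none
Why: Julia–Lythgoe reductive elimination: divalent samarium reduces the sulfone, loss of sulfinate gives a C6 radical and then an organosamarium that expels the C7 acetate, and in the six-membered ring B only the cis C6=C7 alkene can form.

Step 16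
Reactants: 30 (4S,5R,10R)-11,12,14-trimethoxyabieta-6,8,11,13-tetraen-19,20-olide
Product: 32 (4S,5R,10R)-12-hydroxy-11,14-dioxoabieta-6,8,12-trien-19,20-olide, via hydroquinone triol 31 (not isolated)
Conditions: BBr3, CH2Cl2, −78 to 0 °C; then H2O, air, rt
Reagents that add atoms: none
Why: Lewis-acid cleavage of aryl methyl ethers followed by autoxidation: BBr3 removes the three O-methyl groups and air oxidises the 1,2,4-trihydroxyarene to the more stable 2-hydroxy-1,4-benzoquinone tautomer, while the neopentyl C20–O bond of the lactone resists attack by bromide.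

Step 17
Reactants: 32 (4S,5R,10R)-12-hydroxy-11,14-dioxoabieta-6,8,12-trien-19,20-olide
Product: 33 (4S,5R,10R)-12-acetoxy-11,14-dioxoabieta-6,8,12-trien-19,20-olide (target)
Conditions: Ac2O, pyridine, CH2Cl2, 0 °C
Reagents that add atoms: acetic anhydride, CC(=O)OC(C)=O
Why: O-acylation: the acidic C12 hydroxyl group of the hydroxyquinone is the only acylable site, and the mild base and low temperature leave the C5 stereocentre untouched.

Compound list
1 | 2,4,5-trimethoxytoluene | Cc1cc(OC)c(OC)cc1OC | starting material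
2 | acetone | CC(C)=O | starting material
3 | (2,3,6-trimethoxy-5-methylphenyl)lithium | [Li]c1c(OC)c(C)cc(OC)c1OC | intermediate
4 | 2-(2,3,6-trimethoxy-5-methylphenyl)propan-2-ol | CC(C)(O)c1c(OC)c(C)cc(OC)c1OC | intermediate
5 | 3-isopropyl-2,4,5-trimethoxytoluene | CC(C)c1c(OC)c(C)cc(OC)c1OC | intermediate
6 | 2-bromo-5-isopropyl-3,4,6-trimethoxytoluene | CC(C)c1c(OC)c(C)c(Br)c(OC)c1OC | intermediate
7 | dimethyl malonate | COC(=O)CC(=O)OC | starting material
8 | dimethyl 2-(4-isopropyl-2,3,5-trimethoxy-6-methylphenyl)malonate | COC(=O)C(C(=O)OC)c1c(C)c(OC)c(C(C)C)c(OC)c1OC | intermediate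
9 | 1-chloro-3-iodopropane | ClCCCI | starting material
10 | sodium enolate of 8 | COC(=O)C(=C([O-])OC)c1c(C)c(OC)c(C(C)C)c(OC)c1OC.[Na+] | intermediate
11 | dimethyl 2-(3-chloropropyl)-2-(4-isopropyl-2,3,5-trimethoxy-6-methylphenyl)malonate | COC(=O)C(CCCCl)(C(=O)OC)c1c(C)c(OC)c(C(C)C)c(OC)c1OC | intermediate
12 | 2-(3-chloropropyl)-2-(4-isopropyl-2,3,5-trimethoxy-6-methylphenyl)propane-1,3-diol | OCC(CO)(CCCCl)c1c(C)c(OC)c(C(C)C)c(OC)c1OC | intermediate
13 | (S)-5-chloro-2-(hydroxymethyl)-2-(4-isopropyl-2,3,5-trimethoxy-6-methylphenyl)pentyl benzoate | OC[C@](COC(=O)c1ccccc1)(CCCCl)c1c(C)c(OC)c(C(C)C)c(OC)c1OC | intermediate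
14 | (R)-5-chloro-2-formyl-2-(4-isopropyl-2,3,5-trimethoxy-6-methylphenyl)pentyl benzoate | O=C[C@](COC(=O)c1ccccc1)(CCCCl)c1c(C)c(OC)c(C(C)C)c(OC)c1OC | intermediate
15 | ethyl 2-[bis(2,2,2-trifluoroethoxy)phosphoryl]propanoate | CCOC(=O)C(C)P(=O)(OCC(F)(F)F)OCC(F)(F)F | starting material
16 | potassium salt of the α-carbanion of 15 | CCOC(=O)[C-](C)P(=O)(OCC(F)(F)F)OCC(F)(F)F.[K+] | intermediate
17 | ethyl (R,Z)-4-[(benzoyloxy)methyl]-7-chloro-4-(4-isopropyl-2,3,5-trimethoxy-6-methylphenyl)-2-methylhept-2-enoate | CCOC(=O)/C(C)=C\[C@](COC(=O)c1ccccc1)(CCCCl)c1c(C)c(OC)c(C(C)C)c(OC)c1OC | intermediate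
18 | ethyl (R,Z)-7-chloro-4-(hydroxymethyl)-4-(4-isopropyl-2,3,5-trimethoxy-6-methylphenyl)-2-methylhept-2-enoate | CCOC(=O)/C(C)=C\[C@](CO)(CCCCl)c1c(C)c(OC)c(C(C)C)c(OC)c1OC | intermediate
19 | (R)-5-(3-chloropropyl)-5-(4-isopropyl-2,3,5-trimethoxy-6-methylphenyl)-3-methyl-5,6-dihydro-2H-pyran-2-one | CC1=C[C@@](CCCCl)(COC1=O)c1c(C)c(OC)c(C(C)C)c(OC)c1OC | intermediate
20 | (R)-5-(3-chloropropyl)-5-[2-(hydroxymethyl)-4-isopropyl-3,5,6-trimethoxyphenyl]-3-methyl-5,6-dihydro-2H-pyran-2-one | CC1=C[C@@](CCCCl)(COC1=O)c1c(CO)c(OC)c(C(C)C)c(OC)c1OC | intermediate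
21 | 2-[(R)-3-(3-chloropropyl)-5-methyl-6-oxo-3,6-dihydro-2H-pyran-3-yl]-5-isopropyl-3,4,6-trimethoxybenzaldehyde | CC1=C[C@@](CCCCl)(COC1=O)c1c(C=O)c(OC)c(C(C)C)c(OC)c1OC | intermediate
22 | methyl phenyl sulfone | CS(=O)(=O)c1ccccc1 | starting material
23 | [(phenylsulfonyl)methyl]lithium | [Li]CS(=O)(=O)c1ccccc1 | intermediate
24 | (R)-5-(3-chloropropyl)-5-{2-[1-hydroxy-2-(phenylsulfonyl)ethyl]-4-isopropyl-3,5,6-trimethoxyphenyl}-3-methyl-5,6-dihydro-2H-pyran-2-one, C7 epimers | CC1=C[C@@](CCCCl)(COC1=O)c1c(C(O)CS(=O)(=O)c2ccccc2)c(OC)c(C(C)C)c(OC)c1OC | intermediate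
25 | (R)-5-{2-[1-hydroxy-2-(phenylsulfonyl)ethyl]-4-isopropyl-3,5,6-trimethoxyphenyl}-5-(3-iodopropyl)-3-methyl-5,6-dihydro-2H-pyran-2-one, C7 epimers | CC1=C[C@@](CCCI)(COC1=O)c1c(C(O)CS(=O)(=O)c2ccccc2)c(OC)c(C(C)C)c(OC)c1OC | intermediate
26 | dilithium C7-alkoxide C6-carbanion of 25 | CC1=C[C@@](CCCI)(COC1=O)c1c(C([O-])[CH-]S(=O)(=O)c2ccccc2)c(OC)c(C(C)C)c(OC)c1OC.[Li+].[Li+] | intermediate
27 | dilithium salt of the ring-B-closed tricycle (C4=C19 lactone enolate, C7 alkoxide, C1–C3 iodopropyl chain on C10; C5 and C10 as in the target) | COc1c(C(C)C)c(OC)c2c(c1OC)[C@]1(CCCI)COC([O-])=C(C)[C@@H]1C(S(=O)(=O)c1ccccc1)C2[O-].[Li+].[Li+] | intermediate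
28 | lithium C7-alkoxide of (4S,5R,10R)-7-hydroxy-11,12,14-trimethoxy-6-(phenylsulfonyl)abieta-8,11,13-trien-19,20-olide | COc1c(C(C)C)c(OC)c2c(c1OC)[C@]13CCC[C@](C)(C(=O)OC1)[C@@H]3C(S(=O)(=O)c1ccccc1)C2[O-].[Li+] | intermediate
29 | (4S,5R,10R)-7-acetoxy-11,12,14-trimethoxy-6-(phenylsulfonyl)abieta-8,11,13-trien-19,20-olide, C6/C7 epimers | COc1c(C(C)C)c(OC)c2c(c1OC)[C@]13CCC[C@](C)(C(=O)OC1)[C@@H]3C(S(=O)(=O)c1ccccc1)C2OC(C)=O | intermediate
30 | (4S,5R,10R)-11,12,14-trimethoxyabieta-6,8,11,13-tetraen-19,20-olide | COc1c(C(C)C)c(OC)c2c(c1OC)[C@]13CCC[C@](C)(C(=O)OC1)[C@@H]3C=C2 | intermediate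
31 | (4S,5R,10R)-11,12,14-trihydroxyabieta-6,8,11,13-tetraen-19,20-olide | Oc1c(C(C)C)c(O)c2c(c1O)[C@]13CCC[C@](C)(C(=O)OC1)[C@@H]3C=C2 | intermediate
32 | (4S,5R,10R)-12-hydroxy-11,14-dioxoabieta-6,8,12-trien-19,20-olide | OC1=C(C(C)C)C(=O)C2=C(C1=O)[C@]13CCC[C@](C)(C(=O)OC1)[C@@H]3C=C2 | intermediate
33 | (4S,5R,10R)-12-acetoxy-11,14-dioxoabieta-6,8,12-trien-19,20-olide | CC(=O)OC1=C(C(C)C)C(=O)C2=C(C1=O)[C@]13CCC[C@](C)(C(=O)OC1)[C@@H]3C=C2 | target

Total step count: 17. Longest linear sequence: 17.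

Steps most likely to fail

**Step 14 (key step).**
- What may go wrong: the dianion may revert to aldehyde and sulfonyl carbanion. The C7 alkoxide may add to C5 in an oxa-Michael reaction. Proton transfer may quench the C4 enolate before it reaches C3.
- The fallback separates the two ring closures and uses a softer donor. It sets out from 24 and comes back at 29.
- Dess–Martin oxidation should give the β-keto sulfone (R)-5-(3-chloropropyl)-5-{4-isopropyl-3,5,6-trimethoxy-2-[(phenylsulfonyl)acetyl]phenyl}-3-methyl-5,6-dihydro-2H-pyran-2-one F1.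
- Cs2CO3 in MeCN should close ring B by Michael addition of the doubly stabilised C6 carbanion to C5, giving the tricyclic 7-oxo-6-sulfonyl lactone with a chloropropyl chain F2.
- NaI in acetone gives the corresponding iodopropyl tricycle F3.
- KHMDS (2.2 equiv) in THF–DMPU forms the C6,C4 dianion, whose more basic lactone enolate closes ring A to (4S,5R,10R)-11,12,14-trimethoxy-7-oxo-6-(phenylsulfonyl)abieta-8,11,13-trien-19,20-olide F4.
- NaBH4 reduces the C7 ketone to (4S,5R,10R)-7-hydroxy-11,12,14-trimethoxy-6-(phenylsulfonyl)abieta-8,11,13-trien-19,20-olide F5, and Ac2O in pyridine returns to 29.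

**Step 11.**
- What may go wrong: hydride abstraction may be slow at the doubly flanked methyl group. Oxidation may instead occur at the isopropyl group, or lead to oxidative demethylation of the ring.
- The fallback avoids any oxygen at C7 and replaces the Julia elimination by a base-induced loss of sulfinate. It sets out from 19 and comes back at 30.
- Radical benzylic bromination (NBS, AIBN, PhCF3, reflux) should give (R)-5-[2-(bromomethyl)-4-isopropyl-3,5,6-trimethoxyphenyl]-5-(3-chloropropyl)-3-methyl-5,6-dihydro-2H-pyran-2-one F6.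
- Alkylation of 23 at −78 °C gives (R)-5-(3-chloropropyl)-5-{4-isopropyl-3,5,6-trimethoxy-2-[2-(phenylsulfonyl)ethyl]phenyl}-3-methyl-5,6-dihydro-2H-pyran-2-one F7.
- NaI in acetone gives the iodopropyl analogue F8.
- LDA (1.1 equiv) in THF–DMPU triggers the same Michael and alkylation sequence to (4S,5R,10R)-11,12,14-trimethoxy-6-(phenylsulfonyl)abieta-8,11,13-trien-19,20-olide F9.
- KOtBu in THF removes a benzylic C7 proton with loss of sulfinate and returns to 30.

**Step 7.**
- What may go wrong: the catalyst may discriminate poorly between the enantiotopic hydroxymethyl groups next to the hexasubstituted aryl group. The enantiomeric purity may also erode through 1,3-benzoyl migration.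
- The fallback desymmetrises one oxidation level earlier. It sets out from 11 and comes back at 19.
- Enantioselective mono-hydrosilylation of the malonate (ZnEt2, chiral ProPhenol-type ligand, (EtO)2MeSiH, toluene) should give methyl (R)-5-chloro-2-(hydroxymethyl)-2-(4-isopropyl-2,3,5-trimethoxy-6-methylphenyl)pentanoate F10.
- TBSCl and imidazole give its tert-butyldimethylsilyl ether F11.
- DIBAL-H at −78 °C gives the silyloxy aldehyde F12.
- Still–Gennari olefination with 15 gives the (Z)-silyloxy enoate F13.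
- TBAF frees 18, which lactonises to 19.

Further compounds
F1 | step 14 | (R)-5-(3-chloropropyl)-5-{4-isopropyl-3,5,6-trimethoxy-2-[(phenylsulfonyl)acetyl]phenyl}-3-methyl-5,6-dihydro-2H-pyran-2-one | CC1=C[C@@](CCCCl)(COC1=O)c1c(C(=O)CS(=O)(=O)c2ccccc2)c(OC)c(C(C)C)c(OC)c1OC
F2 | step 14 | ring-B-closed tricyclic lactone, 7-oxo, 6-phenylsulfonyl, 3-chloropropyl on C10 (C5 and C10 as in the target, C4 and C6 epimers) | COc1c(C(C)C)c(OC)c2c(c1OC)[C@]1(CCCCl)COC(=O)C(C)[C@@H]1C(S(=O)(=O)c1ccccc1)C2=O
F3 | step 14 | iodopropyl analogue of F2 | COc1c(C(C)C)c(OC)c2c(c1OC)[C@]1(CCCI)COC(=O)C(C)[C@@H]1C(S(=O)(=O)c1ccccc1)C2=O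
F4 | step 14 | (4S,5R,10R)-11,12,14-trimethoxy-7-oxo-6-(phenylsulfonyl)abieta-8,11,13-trien-19,20-olide | COc1c(C(C)C)c(OC)c2c(c1OC)[C@]13CCC[C@](C)(C(=O)OC1)[C@@H]3C(S(=O)(=O)c1ccccc1)C2=O
F5 | step 14 | (4S,5R,10R)-7-hydroxy-11,12,14-trimethoxy-6-(phenylsulfonyl)abieta-8,11,13-trien-19,20-olide | COc1c(C(C)C)c(OC)c2c(c1OC)[C@]13CCC[C@](C)(C(=O)OC1)[C@@H]3C(S(=O)(=O)c1ccccc1)C2O
F6 | step 11 | (R)-5-[2-(bromomethyl)-4-isopropyl-3,5,6-trimethoxyphenyl]-5-(3-chloropropyl)-3-methyl-5,6-dihydro-2H-pyran-2-one | CC1=C[C@@](CCCCl)(COC1=O)c1c(CBr)c(OC)c(C(C)C)c(OC)c1OC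
F7 | step 11 | (R)-5-(3-chloropropyl)-5-{4-isopropyl-3,5,6-trimethoxy-2-[2-(phenylsulfonyl)ethyl]phenyl}-3-methyl-5,6-dihydro-2H-pyran-2-one | CC1=C[C@@](CCCCl)(COC1=O)c1c(CCS(=O)(=O)c2ccccc2)c(OC)c(C(C)C)c(OC)c1OC
F8 | step 11 | (R)-5-(3-iodopropyl)-5-{4-isopropyl-3,5,6-trimethoxy-2-[2-(phenylsulfonyl)ethyl]phenyl}-3-methyl-5,6-dihydro-2H-pyran-2-one | CC1=C[C@@](CCCI)(COC1=O)c1c(CCS(=O)(=O)c2ccccc2)c(OC)c(C(C)C)c(OC)c1OC
F9 | step 11 | (4S,5R,10R)-11,12,14-trimethoxy-6-(phenylsulfonyl)abieta-8,11,13-trien-19,20-olide | COc1c(C(C)C)c(OC)c2c(c1OC)[C@]13CCC[C@](C)(C(=O)OC1)[C@@H]3C(S(=O)(=O)c1ccccc1)C2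
F10 | step 7 | methyl (R)-5-chloro-2-(hydroxymethyl)-2-(4-isopropyl-2,3,5-trimethoxy-6-methylphenyl)pentanoate | COC(=O)[C@](CO)(CCCCl)c1c(C)c(OC)c(C(C)C)c(OC)c1OC
F11 | step 7 | tert-butyldimethylsilyl ether of F10 | COC(=O)[C@](CO[Si](C)(C)C(C)(C)C)(CCCCl)c1c(C)c(OC)c(C(C)C)c(OC)c1OC
F12 | step 7 | 2-[(tert-butyldimethylsilyloxy)methyl]-5-chloro-2-(4-isopropyl-2,3,5-trimethoxy-6-methylphenyl)pentanal, C10 as in 14 | O=C[C@](CO[Si](C)(C)C(C)(C)C)(CCCCl)c1c(C)c(OC)c(C(C)C)c(OC)c1OC
F13 | step 7 | ethyl (Z)-4-[(tert-butyldimethylsilyloxy)methyl]-7-chloro-4-(4-isopropyl-2,3,5-trimethoxy-6-methylphenyl)-2-methylhept-2-enoate, C10 as in 17 | CCOC(=O)/C(C)=C\[C@](CO[Si](C)(C)C(C)(C)C)(CCCCl)c1c(C)c(OC)c(C(C)C)c(OC)c1OC
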